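Ring B is closed last by forging C8–C9 (halimane numbering). The step exploits one feature: quaternary C9 is the exocyclic tertiary terminus of an allyl cation spanning C9, C10 and C1 of ring A. Ionising a C9 carbinol therefore lets the enol carbon C8 of a C7 ketone, tethered through C5 and C6, bond to C9 while the alkene stays at C1=C10. That single operation builds ring B and sets C9 and C8. Its precursor is a ring-A cyclohexene bearing the C9 tertiary allylic alcohol, a 2-oxobutyl arm on C5 cis to the C4 ester, and the side chain already as its propionate, so that no protecting group is left after cyclisation.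

Key step: step 13

Remark: halimane numbering is used throughout; C19 is the ester carbon on C4, C20 the methyl on C9, C17 the methyl on C8.
Remark: the (4R,5R)-diol catalyst of step 1 is assumed to give the (S)-adduct; if the sense proves opposite, its enantiomer is used and nothing else changes.
Remark: geranyl propionate is taken as a purchasable flavour chemical; it is otherwise one acylation from geraniol.

Step 1
Reactants: 1 (E)-3-(tert-butyldimethylsilyloxy)-N,N-dimethylbuta-1,3-dien-1-amine; 2 methacrolein
Product: 4 (S)-1-methyl-4-oxocyclohex-2-ene-1-carbaldehyde, via aminosiloxy cycloadduct 3 (not isolated)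
Conditions: (4R,5R)-2,2-dimethyl-α,α,α′,α′-tetra(1-naphthyl)-1,3-dioxolane-4,5-dimethanol (20 mol%), toluene, −80 °C; then HF (aq.), MeCN, 0 °C
Reagents that add atoms: none
Why: Hydrogen-bond-catalysed Diels–Alder reaction of an aminosiloxydiene with an α-substituted acrolein is established for this pairing, the amino terminus bonding to the carbon that becomes quaternary C4 and the diol-bound aldehyde being attacked on one face, after which acid hydrolyses the silyl enol ether and expels dimethylamine to give the enone.

Step 2
Reactants: 4 (S)-1-methyl-4-oxocyclohex-2-ene-1-carbaldehyde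
Product: 5 (S)-1-methyl-4-oxocyclohex-2-ene-1-carboxylic acid
Conditions: NaClO2, NaH2PO4, 2-methylbut-2-ene, t-BuOH/H2O, 0 °C → rt
Reagents that add atoms: sodium chlorite, [Na+].[O-]Cl=O
Why: Pinnick oxidation converts an aldehyde on a quaternary carbon into the acid without touching the enone, and C4 cannot epimerise because it carries no hydrogen.

Step 3
Reactants: 5 (S)-1-methyl-4-oxocyclohex-2-ene-1-carboxylic acid
Product: 6 methyl (S)-1-methyl-4-oxocyclohex-2-ene-1-carboxylate
Conditions: MeI, K2CO3, DMF, rt
Reagents that add atoms: iodomethane, CI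
Why: SN2 alkylation of the carboxylate is insensitive to the crowding around the carboxyl group and needs neither acid nor a diazo reagent.

Step 4
Reactants: 6 methyl (S)-1-methyl-4-oxocyclohex-2-ene-1-carboxylate
Product: 7 methyl (S)-3-iodo-1-methyl-4-oxocyclohex-2-ene-1-carboxylate
Conditions: I2, pyridine, CH2Cl2, 0 °C → rt
Reagents that add atoms: iodine, II
Why: Amine-mediated α-iodination of a cyclohexenone (Baylis–Hillman-type addition of pyridine, iodination of the enolate, elimination) is routine for 4,4-disubstituted enones and puts the coupling handle on C10.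

Step 5
Reactants: 7 methyl (S)-3-iodo-1-methyl-4-oxocyclohex-2-ene-1-carboxylate
Product: 8 methyl (1S,4R)-4-hydroxy-3-iodo-1-methylcyclohex-2-ene-1-carboxylate
Conditions: (S)-1-methyl-3,3-diphenyltetrahydro-1H,3H-pyrrolo[1,2-c][1,3,2]oxazaborole (15 mol%), BH3·SMe2, THF, −20 °C; then MeOH
Reagents that add atoms: none
Why: Corey–Bakshi–Shibata reduction of α-halo enones is highly face-selective because the iodoalkenyl side behaves as the large group, so the catalyst and not the remote C4 centre fixes the C1 carbinol as (R), that is, cis to the ester.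

Step 6
Reactants: 8 methyl (1S,4R)-4-hydroxy-3-iodo-1-methylcyclohex-2-ene-1-carboxylate; 9 methyl 3-oxopentanoate
Product: 12 methyl (1S,2S)-3-iodo-1-methyl-2-(2-oxobutyl)cyclohex-3-ene-1-carboxylate, via allyl 3-oxopentanoate 10 (not isolated), via keto acid 11 (not isolated)
Conditions: 4-(dimethylamino)pyridine (cat.), xylene, 140 °C, MeOH distilled off
Reagents that add atoms: none
Why: Carroll rearrangement, in which the transesterified keto ester reacts as its enol in a [3,3] shift that delivers C6 to C5 on the face of the departing C1 oxygen (cis to the ester, which sets C5) and moves the alkene to C1=C10 before the keto acid loses CO2.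

Step 7
Reactants: 12 methyl (1S,2S)-3-iodo-1-methyl-2-(2-oxobutyl)cyclohex-3-ene-1-carboxylate
Product: 13 methyl (1S,2S)-2-(2,2-dimethoxybutyl)-3-iodo-1-methylcyclohex-3-ene-1-carboxylate
Conditions: HC(OMe)3, MeOH, p-TsOH (cat.), rt
Reagents that add atoms: trimethyl orthoformate, COC(OC)OC; methanol, CO
Why: Acid-catalysed ketalisation driven by the orthoformate masks the C7 ketone as its most easily cleaved ketal for the steps in which a methyl nucleophile is added at C9.

Step 8
Reactants: 14 geranyl propionate ((2E)-3,7-dimethylocta-2,6-dien-1-yl propanoate)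
Product: 15 (2E)-3-methyl-6-oxohex-2-en-1-yl propanoate
Conditions: O3 (1 equiv), pyridine, CH2Cl2, −78 °C; then Me2S
Reagents that add atoms: ozone, O=[O+][O-]
Why: Ozonolysis is selective for the electron-rich 6,7-alkene because the 2,3-alkene is deactivated by the allylic ester, as known for geranyl acetate, and the E geometry of the remaining alkene is not touched.

Step 9
Reactants: 13 methyl (1S,2S)-2-(2,2-dimethoxybutyl)-3-iodo-1-methylcyclohex-3-ene-1-carboxylate; 15 (2E)-3-methyl-6-oxohex-2-en-1-yl propanoate
Product: 16 (2E)-6-[(5S,6R)-6-(2,2-dimethoxybutyl)-5-(methoxycarbonyl)-5-methylcyclohex-1-en-1-yl]-6-hydroxy-3-methylhex-2-en-1-yl propanoate (both C9 epimers)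
Conditions: CrCl2 (4 equiv), NiCl2 (2 mol%), DMF, rt
Reagents that add atoms: none
Why: Nozaki–Hiyama–Kishi coupling gives an alkenylchromium reagent that adds only to the aldehyde and leaves the propionate, the methyl ester and the ketal alone, the configuration of the new C9 carbinol being irrelevant because it is oxidised next.

Step 10
Reactants: 16 the secondary C9 alcohol from step 9
Product: 17 (2E)-6-[(5S,6R)-6-(2,2-dimethoxybutyl)-5-(methoxycarbonyl)-5-methylcyclohex-1-en-1-yl]-3-methyl-6-oxohex-2-en-1-yl propanoate
Conditions: Dess–Martin periodinane, NaHCO3, CH2Cl2, 0 °C → rt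
Reagents that add atoms: none
Why: Dess–Martin oxidation of the allylic secondary alcohol under buffered conditions gives the enone without disturbing the acid-labile dimethyl ketal.

Step 11
Reactants: 17 the C9 enone from step 10
Product: 18 (2E)-6-[(5S,6R)-6-(2,2-dimethoxybutyl)-5-(methoxycarbonyl)-5-methylcyclohex-1-en-1-yl]-6-hydroxy-3-methylhept-2-en-1-yl propanoate (both C9 epimers)
Conditions: MeMgBr, CeCl3, THF, −78 °C; then NH4Cl (aq.)
Reagents that add atoms: methylmagnesium bromide, C[Mg]Br
Why: Organocerium 1,2-addition of a methyl group to the hindered enone is fast at low temperature and suppresses enolisation and attack on the two esters, and the C9 epimer mixture is harmless because both epimers ionise to the same cation.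

Step 12
Reactants: 18 the tertiary C9 alcohol with the C7 dimethyl ketal
Product: 19 (2E)-6-hydroxy-6-[(5S,6R)-5-(methoxycarbonyl)-5-methyl-6-(2-oxobutyl)cyclohex-1-en-1-yl]-3-methylhept-2-en-1-yl propanoate (both C9 epimers)
Conditions: pyridinium p-toluenesulfonate (10 mol%), acetone/H2O 10:1, rt
Reagents that add atoms: water, O
Why: Hydrolysis of an acyclic dimethyl ketal with a pyridinium salt in wet acetone is mild enough to leave the tertiary allylic alcohol, the allylic propionate and the methyl ester intact.

Step 13
Reactants: 19 the C9 tertiary allylic alcohol with the C5 2-oxobutyl arm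
Product: 20 methyl (4S,5R,8S,9S)-7-oxo-15-(propanoyloxy)halima-1(10),13E-dien-19-oate
Conditions: Bi(OTf)3 (5 mol%), MeNO2, 0 °C; Et3N quench at full conversion
Reagents that add atoms: none
Why: Bi(OTf)3 ionises either C9 epimer of 19, directly or through the oxygen-bridged hemiketal that forms reversibly, to the allyl cation over C9, C10 and C1, and the (Z)-enol of the C7 ketone attacks C9 through C8, loss of the oxygen-bound proton then giving 20. The closest known reaction type is the Lewis- or Brønsted-acid-catalysed dehydrative SN1 α-allylation of ketones and 1,3-dicarbonyl compounds by tertiary allylic alcohols, here run intramolecularly. Ring B closes in a 6-(enolendo)-endo-trig mode through a chair. C9 is controlled by the geometry of the cation, the methyl group taking the crowded in-plane site beside C5 and so ending axial and cis to H5 while the longer C11 chain sits beside H1 and ends equatorial, and C8 is controlled by the (Z)-enol, which places C17 equatorial, the reaction being quenched at full conversion so that this centre does not equilibrate. The selectivity needed is bonding at C9 and not at C1, which would also close a six-membered ring but as a bridged bicyclononanone: the pseudoaxial C6 arm on C5 stands about 75° from C9 and 105° from C1, so C9 is reached from the resting half-chair of ring A whereas C1 is reached only when ring A distorts, and C9 also carries the larger share of the charge. The propionate keeps the side-chain allylic C–O bond from ionising and its alkene from competing, and the C6 enol cannot react because it would close a four-membered ring.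

Step 14
Reactants: 20 the bicyclic C7 ketone
Product: 21 methyl (4S,5R,8S,9S)-7-hydroxy-15-(propanoyloxy)halima-1(10),13E-dien-19-oate (C7 epimers)
Conditions: NaBH4, MeOH/THF, 0 °C
Reagents that add atoms: none
Why: Borohydride reduction of the only ketone, run directly after the cyclisation so that C8 cannot drift, gives the C7 alcohol whose configuration is irrelevant, while both esters survive at 0 °C.

Step 15
Reactants: 21 the C7 alcohol
Product: 22 methyl (4S,5R,8S,9S)-7-[(1H-imidazol-1-ylcarbonothioyl)oxy]-15-(propanoyloxy)halima-1(10),13E-dien-19-oate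
Conditions: 1,1′-thiocarbonyldiimidazole, 4-(dimethylamino)pyridine (cat.), 1,2-dichloroethane, 70 °C
Reagents that add atoms: 1,1′-thiocarbonyldiimidazole, S=C(n1ccnc1)n1ccnc1
Why: Acyl-transfer thiocarbonylation, the first stage of the Barton–McCombie deoxygenation, works on hindered secondary alcohols under near-neutral conditions that spare the esters.

Step 16
Reactants: 22 the C7 imidazole thiocarbamate
Product: 23 methyl (4S,5R,8R,9S)-15-(propanoyloxy)halima-1(10),13E-dien-19-oate
Conditions: Bu3SnH, AIBN (cat.), toluene, 100 °C
Reagents that add atoms: none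
Why: Barton–McCombie radical deoxygenation, in which the stannyl radical adds to sulfur, the C7–O bond fragments and the secondary C7 radical, which has no fast cyclisation open to it, is reduced by the tin hydride with the esters and both alkenes untouched.

Compound list
1 | (E)-3-(tert-butyldimethylsilyloxy)-N,N-dimethylbuta-1,3-dien-1-amine | CN(C)/C=C/C(=C)O[Si](C)(C)C(C)(C)C | starting material
2 | methacrolein (2-methylprop-2-enal) | CC(=C)C=O | starting material
3 | (1S)-4-(tert-butyldimethylsilyloxy)-2-(dimethylamino)-1-methylcyclohex-3-ene-1-carbaldehyde (amino-bearing carbon unassigned, lost on elimination) | C[C@@]1(C=O)C(N(C)C)C=C(O[Si](C)(C)C(C)(C)C)CC1 | intermediate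
4 | (S)-1-methyl-4-oxocyclohex-2-ene-1-carbaldehyde | C[C@@]1(C=O)C=CC(=O)CC1 | intermediate
5 | (S)-1-methyl-4-oxocyclohex-2-ene-1-carboxylic acid | C[C@@]1(C(=O)O)C=CC(=O)CC1 | intermediate
6 | methyl (S)-1-methyl-4-oxocyclohex-2-ene-1-carboxylate | C[C@@]1(C(=O)OC)C=CC(=O)CC1 | intermediate
7 | methyl (S)-3-iodo-1-methyl-4-oxocyclohex-2-ene-1-carboxylate | C[C@@]1(C(=O)OC)C=C(I)C(=O)CC1 | intermediate
8 | methyl (1S,4R)-4-hydroxy-3-iodo-1-methylcyclohex-2-ene-1-carboxylate (hydroxyl cis to the ester) | C[C@@]1(C(=O)OC)C=C(I)[C@H](O)CC1 | intermediate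
9 | methyl 3-oxopentanoate | CCC(=O)CC(=O)OC | starting material
10 | (1R,4S)-2-iodo-4-(methoxycarbonyl)-4-methylcyclohex-2-en-1-yl 3-oxopentanoate | C[C@@]1(C(=O)OC)C=C(I)[C@H](OC(=O)CC(=O)CC)CC1 | intermediate
11 | 2-[(1S,6S)-2-iodo-6-(methoxycarbonyl)-6-methylcyclohex-2-en-1-yl]-3-oxopentanoic acid (α-carbon unassigned, lost on decarboxylation) | IC1=CCC[C@](C)(C(=O)OC)[C@@H]1C(C(=O)O)C(=O)CC | intermediate
12 | methyl (1S,2S)-3-iodo-1-methyl-2-(2-oxobutyl)cyclohex-3-ene-1-carboxylate (arm cis to the ester) | IC1=CCC[C@](C)(C(=O)OC)[C@@H]1CC(=O)CC | intermediate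
13 | methyl (1S,2S)-2-(2,2-dimethoxybutyl)-3-iodo-1-methylcyclohex-3-ene-1-carboxylate | IC1=CCC[C@](C)(C(=O)OC)[C@@H]1CC(OC)(OC)CC | intermediate
14 | geranyl propionate, (2E)-3,7-dimethylocta-2,6-dien-1-yl propanoate | CCC(=O)OC/C=C(\C)CCC=C(C)C | starting material
15 | (2E)-3-methyl-6-oxohex-2-en-1-yl propanoate | CCC(=O)OC/C=C(\C)CCC=O | intermediate
16 | (2E)-6-[(5S,6R)-6-(2,2-dimethoxybutyl)-5-(methoxycarbonyl)-5-methylcyclohex-1-en-1-yl]-6-hydroxy-3-methylhex-2-en-1-yl propanoate (C9 epimers) | CCC(=O)OC/C=C(\C)CCC(O)C1=CCC[C@](C)(C(=O)OC)[C@@H]1CC(OC)(OC)CC | intermediate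
17 | (2E)-6-[(5S,6R)-6-(2,2-dimethoxybutyl)-5-(methoxycarbonyl)-5-methylcyclohex-1-en-1-yl]-3-methyl-6-oxohex-2-en-1-yl propanoate | CCC(=O)OC/C=C(\C)CCC(=O)C1=CCC[C@](C)(C(=O)OC)[C@@H]1CC(OC)(OC)CC | intermediate
18 | (2E)-6-[(5S,6R)-6-(2,2-dimethoxybutyl)-5-(methoxycarbonyl)-5-methylcyclohex-1-en-1-yl]-6-hydroxy-3-methylhept-2-en-1-yl propanoate (C9 epimers) | CCC(=O)OC/C=C(\C)CCC(C)(O)C1=CCC[C@](C)(C(=O)OC)[C@@H]1CC(OC)(OC)CC | intermediate
19 | (2E)-6-hydroxy-6-[(5S,6R)-5-(methoxycarbonyl)-5-methyl-6-(2-oxobutyl)cyclohex-1-en-1-yl]-3-methylhept-2-en-1-yl propanoate (C9 epimers; key-step precursor) | CCC(=O)OC/C=C(\C)CCC(C)(O)C1=CCC[C@](C)(C(=O)OC)[C@@H]1CC(=O)CC | intermediate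
20 | methyl (4S,5R,8S,9S)-7-oxo-15-(propanoyloxy)halima-1(10),13E-dien-19-oate (H5, C17 and C20 on one face; C19 and the C9 side chain on the other) | CCC(=O)OC/C=C(\C)CC[C@]1(C)C2=CCC[C@](C)(C(=O)OC)[C@@H]2CC(=O)[C@H]1C | intermediate
21 | methyl (4S,5R,8S,9S)-7-hydroxy-15-(propanoyloxy)halima-1(10),13E-dien-19-oate (C7 epimers) | CCC(=O)OC/C=C(\C)CC[C@]1(C)C2=CCC[C@](C)(C(=O)OC)[C@@H]2CC(O)[C@H]1C | intermediate
22 | methyl (4S,5R,8S,9S)-7-[(1H-imidazol-1-ylcarbonothioyl)oxy]-15-(propanoyloxy)halima-1(10),13E-dien-19-oate (C7 epimers) | CCC(=O)OC/C=C(\C)CC[C@]1(C)C2=CCC[C@](C)(C(=O)OC)[C@@H]2CC(OC(=S)n3ccnc3)[C@H]1C | intermediate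
23 | methyl (4S,5R,8R,9S)-15-(propanoyloxy)halima-1(10),13E-dien-19-oate | CCC(=O)OC/C=C(\C)CC[C@]1(C)C2=CCC[C@](C)(C(=O)OC)[C@@H]2CC[C@H]1C | target

Total step count: 16. Longest linear sequence: 15 steps (steps 1–7, then 9–16); step 8 is the one-step side branch.

Steps most likely to fail

Step 13. The allyl cation may partition toward the ring terminus C1, where the same enol would close a bridged bicyclo[3.3.1]nonanone, or lose a proton to dienes. The two cation geometries may also be told apart only weakly at C9, since a methyl group and a primary chain differ little in size. C8 may epimerise if the ketone stays in acid. The fallback sets out from 19 and returns at 20. LiN(SiMe3)2 and Me3SiCl in THF at −78 °C should silylate the carbinol and trap the kinetic (Z)-enolate on the ethyl side, giving (2E)-6-[(5S,6R)-5-(methoxycarbonyl)-5-methyl-6-{(2Z)-2-[(trimethylsilyl)oxy]but-2-en-1-yl}cyclohex-1-en-1-yl]-3-methyl-6-[(trimethylsilyl)oxy]hept-2-en-1-yl propanoate F1. A catalytic amount of Me3SiOTf in CH2Cl2 at −78 °C then ionises the tertiary allylic silyl ether, and the enol silane is alkylated within the ion pair (Mukaiyama-type SN1 alkylation of an enol silane by a tertiary allylic ether). The pre-formed nucleophile of fixed geometry and the aprotic, cold medium remove the protic equilibria through which the dienes and the C8 epimer arise; they do not by themselves guarantee C9 over C1.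

Step 6. The rearrangement may stall, or the keto ester may fall back to 8 by deacylation, at the temperature needed to force a C–C bond onto the carbon next to quaternary C4. The fallback sets out from 8 and returns at 12. Johnson–Claisen rearrangement with triethyl orthoacetate and a trace of propionic acid at 140 °C, which proceeds through a ketene acetal and is reliable at crowded cyclohexenyl termini, should give ethyl 2-[(1S,6S)-2-iodo-6-(methoxycarbonyl)-6-methylcyclohex-2-en-1-yl]acetate F2 with the same transfer of chirality from C1 to C5. N,O-Dimethylhydroxylamine hydrochloride and i-PrMgCl at −20 °C should convert only the unhindered ethyl ester into methyl (1S,2S)-3-iodo-2-{2-[methoxy(methyl)amino]-2-oxoethyl}-1-methylcyclohex-3-ene-1-carboxylate F3. EtMgBr in THF at 0 °C then gives the ethyl ketone 12.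

Step 12. Acid may ionise the C9 carbinol before the ketal is gone, leading to allylic transposition to C1 or dehydration outside the controlled conditions of step 13. The fallback sets out from 18 and returns at 20. Ketal cleavage and cyclisation are merged in one flask: Bi(OTf)3 (5 mol%) in MeNO2 containing two equivalents of water at 0 °C, so that 19 forms and is consumed without isolation. No new compound is made (F0).

Further compounds
F1 | step 13 | (2E)-6-[(5S,6R)-5-(methoxycarbonyl)-5-methyl-6-{(2Z)-2-[(trimethylsilyl)oxy]but-2-en-1-yl}cyclohex-1-en-1-yl]-3-methyl-6-[(trimethylsilyl)oxy]hept-2-en-1-yl propanoate | CCC(=O)OC/C=C(\C)CCC(C)(O[Si](C)(C)C)C1=CCC[C@](C)(C(=O)OC)[C@@H]1C/C(O[Si](C)(C)C)=C/C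
F2 | step 6 | ethyl 2-[(1S,6S)-2-iodo-6-(methoxycarbonyl)-6-methylcyclohex-2-en-1-yl]acetate | IC1=CCC[C@](C)(C(=O)OC)[C@@H]1CC(=O)OCC
F3 | step 6 | methyl (1S,2S)-3-iodo-2-{2-[methoxy(methyl)amino]-2-oxoethyl}-1-methylcyclohex-3-ene-1-carboxylate | IC1=CCC[C@](C)(C(=O)OC)[C@@H]1CC(=O)N(C)OC
F0 | step 12 | none | none
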